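**Remarks and assumptions**

- Gibberellane atom numbers are used for every intermediate: C7 is the carboxyl carbon on C6, C17 the exocyclic methylene carbon, C18 the methyl and C19 the carboxyl carbon on C4, C20 the carbon on C10. β is the face of ring B that carries H-5, H-9 and the C8–C15 bond; α is the face that carries C20 and C19.
- TBS = tert-butyldimethylsilyl, TES = triethylsilyl, TMSE = 2-(trimethylsilyl)ethyl.
- Assumption: compounds 20 to 26 are drawn with H-5 β, the result expected from protonation of enolate 19 anti to C20. Either C5 epimer serves, because C5 becomes trigonal in 28.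
- Assumption: acid 33 and the target are drawn as open aldehyde acids; ring–chain tautomerism between C20 and the C19 carboxyl does not affect the route.

## Analysis of the target

The target is a C20 gibberellin with a 6-5-6-5 skeleton: ring A (C1–C5, C10), cyclopentane ring B (C5, C6, C8, C9, C10), ring C (C8, C9, C11–C14) and ring D (C8, C13–C16). Rings C and D form a bicyclo[3.2.1]octane that carries the exocyclic C16=C17 alkene and the tertiary 13-hydroxyl. There are eight stereocentres (C3, C4, C5, C6, C8, C9, C10, C13), three of them quaternary carbons (C4, C8, C10) and one a bridgehead carbinol (C13). The A/B fusion is trans (H-5 β, C20 α), H-5 and H-6 are trans, the B/C fusion is cis (H-9 and C15 both β), the 3-hydroxyl is cis to the C18 methyl and trans to the C19 carboxyl, and C19 and C20 are 1,3-diaxial on the α face. The sensitive points are: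

- the β-hydroxy acid at C3/C4, which epimerises by retro-aldol cleavage in base while C19 is an ester;
- the C20 aldehyde beside the C19 carboxyl, since a C20 alcohol would lactonise onto C19;
- the epimerisable C6;
- the tertiary allylic alcohol, which rearranges in strong acid.

The difficulty lies in the congestion around C5, which sits between two quaternary carbons, and in keeping three carbonyl carbons (C7, C19, C20) at different oxidation levels. The strategy rests on ring B: the C9 methine lies between the quaternary C10 and C8, and C6 links C5 to C8. This is the pattern left when a cross-conjugated dienone with C6 as its carbonyl closes the C9–C10 bond by conrotation and the resulting oxyallyl cation is trapped at C8.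

## Retrosynthetic reasoning

**Endgame (34 ⇐ 33 ⇐ 32 ⇐ 31).** The last operations only unmask groups. C20 has to reach the aldehyde level without passing through a free alcohol, because a C20 hydroxyl next to the diaxial C19 ester would close a δ-lactone. C20 is therefore carried as a primary triethylsilyl ether that is oxidised directly (31 to 32). The aldehyde then assists hydrolysis of the hindered C19 methyl ester (32 to 33). The remaining silicon-based groups on O3, O13 and the C7 carboxyl fall together with fluoride (33 to 34), at a stage where C19 is a carboxylate and retro-aldol at C3–C4 is not possible.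

**C6–C7 bond and the C5/C6 centres (31 ⇐ 30 ⇐ 29 ⇐ 28 ⇐ 26).** The C6–C7 bond is cut because the key step leaves a ketone exactly at C6. Its enol triflate 28 is carbonylated to enoate 29, one-electron reduction sets H-5 on the open β face (30), and base equilibration sets C6 (31). This sequence is placed after ring D on purpose. An acylpalladium at C6 beside a C8 allyl group would insert that alkene to form a five-membered ketone, so the allyl group must be consumed first.

**Ring D (26 ⇐ 25 ⇐ 24 ⇐ 23 ⇐ 22 ⇐ 21 ⇐ 20).** The C16=C17 alkene is cut back to the ketone 25, and the C13–C16 bond to a keto aldehyde 22 by a pinacol transform. The allyl group of 20 supplies C15 and C16 (C17 is lost on cleavage and returned by methylenation), and the dithiolane supplies the C13 ketone. The C13 configuration needs no control, since the new bond can only form on the face where C15 already sits.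

**Key disconnection (20 ⇐ 17 + 18).** Cutting C9–C10 and C8–C15 removes ring B, two quaternary carbons and four stereocentres at once and leaves two monocyclic halves joined through the C6 carbonyl. Forward, dienone 17 must close by 4π conrotation on the correct face of ring A, and allylsilane 18 must capture the cation at C8.

**Dienone (17 ⇐ 16 ⇐ 11 + 15).** The C5–C6 bond is cut between a ring A vinyl triflate 11 and a ring C enal 15. A nickel/chromium-mediated addition is chosen because the organometallic is not basic and tolerates the ester and silyl ethers. Oxidation of the bis-allylic alcohol 16 gives 17.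

**Ring A (11 ⇐ 9 ⇐ 6 ⇐ 5 ⇐ 4 ⇐ 3 ⇐ 1).** C20 is attached by an aldol reaction at the only enolisable position of ketone 6, and the same ketone becomes the C5 triflate. Both ring A stereocentres come from one desymmetrising reduction of the prochiral diketo ester 4. The quaternary C4 of 4 is made by reductive methylation of aromatic ester 1, because acylating the enolate of a 2-alkyl-1,3-dione tends to go to oxygen.

**Ring C (15 ⇐ 14 ⇐ 13 ⇐ 12).** The masked C13 ketone must be 1,3 to C8 through C14, with the alkene at C8=C9. A six-membered building block with 1,4-related oxygen functions would place the masked ketone on C12 and cannot be used. Birch reduction of the meta-substituted anisole 12 gives exactly the needed pattern in 13, and a dithiolane is used for C13 because an O,O-acetal would be allylated under the conditions of the key step.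

## Alternatives that were turned down

**Alternative 1:** The C8–C14 bond is cut, so ring C closes last. The methyl ketone enolate (C14) of the ring B enoate A2 adds to C8, the β-carbon of the C6=C8 enoate, to give tricycle A1.
- For it: C7 arrives at the ester level, which saves the four steps spent here on triflate, carbonylation, reduction and epimerisation. The propargyl group on C8 could close ring D directly to the 13-hydroxy-16-methylene unit, and an intramolecular addition can only give the cis B/C fusion. On these points it is stronger than the chosen route.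
- Against it: the acceptor carbon is the fully substituted end of a tetrasubstituted enoate, and conjugate additions of ketone enolates that create a quaternary carbon are reversible with the equilibrium on the open side. In addition A2 already contains ring B with C5, C9 and C10 set next to the quaternary C4, so the hardest part of the molecule must be solved beforehand by other means, in a linear sequence.
- Comparison: the chosen route forms C10 and C8 together in the ring B closure and is convergent from two monocycles.

**Alternative 2:** The C3–C4 and C5–C10 bonds are cut. The silyloxydiene of triene A4 adds to its alkylidene malonate to give tetracycle A3, forming rings A and B together.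
- For it: two rings and three stereocentres are made in one step, and the bicyclo[3.2.1]octane is built early on simple material. The chosen route closes ring D late in a crowded molecule, so here the alternative is stronger.
- Against it: C4 emerges with two equal esters that must be told apart and one of them reduced to methyl. C1=C2 must be saturated and C7 raised from the alcohol to the acid level, which adds roughly six to eight corrective steps. The diene terminus C10 is disubstituted, with C20 forced into the inward position, which disfavours the s-cis conformer and slows the cycloaddition. Endo/exo and facial control relative to C6 and C9 are open.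
- Comparison: the chosen route carries C18 and C19 correctly from the first ring A intermediate and needs no later differentiation.

**Alternative 3:** Ring B is derived from a six-membered ring. Photolysis of the diazo ketone A6 in an alcohol contracts ring B, moving C8 from C7 to C6, and gives the fully protected target A5.
- For it: the rearrangement is dependable, the migrating C8 keeps its configuration, the step sits at the very end, and C6 can be corrected by epimerisation. As a single step it is more reliable than the ring B closure chosen here.
- Against it: it does not simplify the problem. A6 is a fully functionalised 6-6-6-5 tetracycle with all eight stereocentres, three quaternary carbons and the C19/C20 oxidation pattern in place. Diazo transfer to C6 next to the hindered C5 needs prior activation.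
- Comparison: the step count would clearly exceed that of a route whose key step itself builds ring B from two simple rings.

Key step: step 12

## Route

Step 1
Reactants: 1 methyl 2,6-dimethoxybenzoate
Product: 3 methyl 2,6-dimethoxy-1-methylcyclohexa-2,5-diene-1-carboxylate, via potassium dienolate 2 (not isolated)
Conditions: K, NH3(l), THF, t-BuOH (1 equiv), −78 °C; then MeI, −78 °C to rt
Reagents that add atoms: iodomethane, CI
Why: Birch reductive alkylation: the ester directs reduction to C1/C4 of the arene while both methoxy groups stay on the enol ether double bonds, and dienolate 2 is C-methylated at the carbon that becomes C4; one equivalent of proton source at low temperature limits loss of the ortho methoxy groups.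

Step 2
Reactants: 3 methyl 2,6-dimethoxy-1-methylcyclohexa-2,5-diene-1-carboxylate
Product: 4 methyl 1-methyl-2,6-dioxocyclohexane-1-carboxylate
Conditions: 1 M HCl, THF, 0 °C to rt
Reagents that add atoms: water, O
Why: Acid hydrolysis of the two enol ethers unmasks the prochiral 1,3-dione; acid is used because the non-enolisable diketo ester would suffer retro-Claisen opening with alkoxide.

Step 3
Reactants: 4 methyl 1-methyl-2,6-dioxocyclohexane-1-carboxylate
Product: 5 methyl (1R,6S)-6-hydroxy-1-methyl-2-oxocyclohexane-1-carboxylate
Conditions: H2 (50 atm), RuCl2[(S)-BINAP] (1 mol%), MeOH, 40 °C, stopped after 1 equiv H2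
Reagents that add atoms: none
Why: Noyori hydrogenation of a β-keto ester used as an enantiotopic-group-selective desymmetrisation: chelation of ketone and ester to ruthenium holds the ester equatorial and the methyl axial, hydride is delivered anti to the methyl so that the hydroxyl ends up trans to the ester (C4), and the ligand fixes the (S) carbinol (C3) by the usual sense for β-keto esters (the (R) ligand is used if the sense is reversed). The second carbonyl is the mismatched one and should react more slowly.

Step 4
Reactants: 5 methyl (1R,6S)-6-hydroxy-1-methyl-2-oxocyclohexane-1-carboxylate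
Product: 6 methyl (1R,6S)-6-(tert-butyldimethylsilyloxy)-1-methyl-2-oxocyclohexane-1-carboxylate
Conditions: TBSOTf, 2,6-lutidine, CH2Cl2, −78 to 0 °C
Reagents that add atoms: tert-butyldimethylsilyl triflate, CC(C)(C)[Si](C)(C)OS(=O)(=O)C(F)(F)F
Why: Silylation under non-basic conditions caps the β-hydroxy ketone before any base is used (retro-aldol risk) and installs the bulky C3 group that later biases the ring A conformation.

Step 5
Reactants: 6 methyl (1R,6S)-6-(tert-butyldimethylsilyloxy)-1-methyl-2-oxocyclohexane-1-carboxylate
Product: 9 methyl (1R,6S)-6-(tert-butyldimethylsilyloxy)-1-methyl-2-oxo-3-[(triethylsilyloxy)methyl]cyclohexane-1-carboxylate (both epimers at ring carbon 3), via lithium enolate 7 (not isolated), via lithium aldolate 8 (not isolated)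
Conditions: LDA, THF, −78 °C; CH2O (monomeric, THF solution), −78 °C; TESCl, −78 to 0 °C
Reagents that add atoms: formaldehyde, C=O; chlorotriethylsilane, CC[Si](Cl)(CC)CC
Why: The ketone has only one enolisable position (C10), so the aldol reaction with formaldehyde attaches C20 there; silylating aldolate 8 in the flask prevents retro-aldol and acyl transfer to the C19 ester. The C10 configuration is irrelevant because C10 becomes trigonal in step 6.

Step 6
Reactants: 9 methyl (1R,6S)-6-(tert-butyldimethylsilyloxy)-1-methyl-2-oxo-3-[(triethylsilyloxy)methyl]cyclohexane-1-carboxylate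
Product: 11 methyl (1R,6S)-6-(tert-butyldimethylsilyloxy)-1-methyl-3-[(triethylsilyloxy)methyl]-2-(trifluoromethylsulfonyloxy)cyclohex-2-ene-1-carboxylate, via potassium enolate 10 (not isolated)
Conditions: KHMDS, PhNTf2, THF, −78 °C
Reagents that add atoms: N-phenylbis(trifluoromethanesulfonimide), O=S(=O)(N(c1ccccc1)S(=O)(=O)C(F)(F)F)C(F)(F)F
Why: Only C10–H is α to the ketone, so enolate 10 forms regiospecifically and O-triflation gives the tetrasubstituted C5=C10 enol triflate; low temperature with the triflating agent already present suppresses β-elimination of the silyloxy group.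

Step 7
Reactants: 12 3-methoxybenzyl alcohol
Product: 13 (5-methoxycyclohexa-1,4-dien-1-yl)methanol
Conditions: Li, NH3(l), THF, t-BuOH, −78 to −33 °C; NH4Cl
Reagents that add atoms: none
Why: Birch reduction of a meta-substituted anisole leaves the methoxy carbon and the CH2O-bearing carbon on the two double bonds, which gives the enol ether carbon (C13) 1,3 to the carbon that carries C6 and the C8=C9 alkene already in place; the benzylic C–O bond survives as its alkoxide.

Step 8
Reactants: 13 (5-methoxycyclohexa-1,4-dien-1-yl)methanol
Product: 14 (1,4-dithiaspiro[4.5]dec-7-en-7-yl)methanol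
Conditions: HSCH2CH2SH, p-TsOH·H2O (cat.), CH2Cl2, 0 °C
Reagents that add atoms: ethane-1,2-dithiol, SCCS
Why: Acid-catalysed exchange: protonation of the enol ether at C12 gives an oxocarbenium ion that the dithiol traps before the β,γ-alkene can move into conjugation. A dithiolane is chosen because an O,O-acetal would undergo Hosomi–Sakurai allylation in step 12.

Step 9
Reactants: 14 (1,4-dithiaspiro[4.5]dec-7-en-7-yl)methanol
Product: 15 1,4-dithiaspiro[4.5]dec-7-ene-7-carbaldehyde
Conditions: MnO2, CH2Cl2, rt
Reagents that add atoms: none
Why: MnO2 oxidises the allylic alcohol selectively and leaves the thioacetal sulfur untouched.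

Step 10
Reactants: 11 methyl (1R,6S)-6-(tert-butyldimethylsilyloxy)-1-methyl-3-[(triethylsilyloxy)methyl]-2-(trifluoromethylsulfonyloxy)cyclohex-2-ene-1-carboxylate; 15 1,4-dithiaspiro[4.5]dec-7-ene-7-carbaldehyde
Product: 16 methyl (1S,6S)-6-(tert-butyldimethylsilyloxy)-2-[(1,4-dithiaspiro[4.5]dec-7-en-7-yl)(hydroxy)methyl]-1-methyl-3-[(triethylsilyloxy)methyl]cyclohex-2-ene-1-carboxylate (both carbinol epimers)
Conditions: CrCl2 (6 equiv), NiCl2 (2 mol%), DMF, 25 °C
Reagents that add atoms: none
Why: Nozaki–Hiyama–Kishi coupling: nickel inserts into the vinyl triflate and transmetalation gives a non-basic vinylchromium that adds 1,2 to the enal, forming C5–C6 in the presence of the ester, silyl ethers and dithiolane. The new carbinol centre is removed in step 11.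

Step 11
Reactants: 16 methyl (1S,6S)-6-(tert-butyldimethylsilyloxy)-2-[(1,4-dithiaspiro[4.5]dec-7-en-7-yl)(hydroxy)methyl]-1-methyl-3-[(triethylsilyloxy)methyl]cyclohex-2-ene-1-carboxylate
Product: 17 methyl (1S,6S)-6-(tert-butyldimethylsilyloxy)-2-(1,4-dithiaspiro[4.5]dec-7-ene-7-carbonyl)-1-methyl-3-[(triethylsilyloxy)methyl]cyclohex-2-ene-1-carboxylate
Conditions: Dess–Martin periodinane, NaHCO3, CH2Cl2, 0 °C
Reagents that add atoms: none
Why: Dess–Martin oxidation of the hindered bis-allylic alcohol under buffered anhydrous conditions, in which the dithiolane is stable, gives the cross-conjugated dienone.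

Step 12
Reactants: 17 methyl (1S,6S)-6-(tert-butyldimethylsilyloxy)-2-(1,4-dithiaspiro[4.5]dec-7-ene-7-carbonyl)-1-methyl-3-[(triethylsilyloxy)methyl]cyclohex-2-ene-1-carboxylate; 18 allyltrimethylsilane
Product: 20 A/B/C tricyclic C6 ketone (8β-allyl; 9β-H; 10α-CH2OTES; 5β-H; 4β-CH3; 4α-CO2CH3; 3β-OTBS; C13 dithiolane), via difluoroboron enolate 19 (not isolated)
Conditions: BF3·OEt2 (1.5 equiv), 18 (5 equiv), CH2Cl2, −78 to −20 °C; aq. NaHCO3
Reagents that add atoms: none
Why: BF3 binds the C6 carbonyl of 17 to give a pentadienyl cation, whose thermal 4π conrotatory electrocyclisation forms C9–C10 and closes the five-membered ring B; the closest known reaction type is the interrupted Nazarov cyclisation of α,α′-disubstituted dienones with allylsilane capture. Both termini are locked in rings, so C20 and H-9 are the inward groups and conrotation must place them trans (C20 α, H-9 β), which is the C9/C10 relation of the target. The selectivity the step needs is the sense of rotation relative to ring A: the trans C3 silyl ether and C4 ester are expected to sit diaxial, which removes their gauche contact and keeps the smaller methyl next to the O–BF3 group, so C9 should bond to C10 on the β face, anti to the axial ester. The oxyallyl cation (C5–C6–C8) is then captured by 18 at C8, since C5 lies between the quaternary C4 and C10 and is inaccessible. Capture occurs on the β face, anti to C11 of the folded cis B/C unit, forming C8–C15 and the C8 stereocentre, and loss of the silyl group to fluoride gives enolate 19. The same congestion at C5 should block closure of the β-silyl cation onto C5, the [3+2] pathway. Work-up protonates 19 at C5 anti to C20, although this centre is erased in step 19. The α-substituents on both vinyl groups (C4 and C14) favour the reactive s-trans/s-trans conformer and stabilise the oxyallyl cation, which is what lets capture compete with proton loss.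

Step 13
Reactants: 20 A/B/C tricyclic C6 ketone with C13 dithiolane
Product: 21 A/B/C tricyclic 6,13-diketone (8β-allyl; otherwise as 20)
Conditions: PhI(OCOCF3)2, NaHCO3, MeCN/H2O (9:1), 0 °C
Reagents that add atoms: water, O
Why: Oxidative hydrolysis of the dithiolane with hypervalent iodine is done first because the periodate used next would oxidise sulfur; the alkene, esters and (buffered) silyl ethers survive.

Step 14
Reactants: 21 A/B/C tricyclic 6,13-diketone
Product: 22 keto aldehyde (C16 aldehyde on the C8 CH2 group; 6,13-dioxo; otherwise as 21)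
Conditions: OsO4 (2 mol%), NaIO4, 2,6-lutidine, dioxane/H2O (3:1), rt
Reagents that add atoms: osmium tetroxide, O=[Os](=O)(=O)=O; sodium periodate, [Na+].[O-]I(=O)(=O)=O
Why: Lemieux–Johnson cleavage of the terminal alkene removes C17 and leaves C16 as an aldehyde, 1,5 to the C13 ketone through the quaternary C8.

Step 15
Reactants: 22 keto aldehyde
Product: 23 tetracyclic 13,16-diol with C6 ketone (ring D closed; C16 carbinol either epimer)
Conditions: SmI2 (3 equiv), THF, −78 to 0 °C
Reagents that add atoms: none
Why: SmI2 pinacol cyclisation: the aldehyde ketyl adds to the C13 ketone and closes the five-membered ring D (5-exo). Since C15 is fixed on the β face of C8, the C13–C16 bond can only form on that face, which sets C13. The hindered C6 ketone cannot take part, as that would need a four-membered ring.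

Step 16
Reactants: 23 tetracyclic 13,16-diol with C6 ketone
Product: 24 13-hydroxy-6,16-diketone
Conditions: SO3·pyridine, DMSO, i-Pr2NEt, CH2Cl2, 0 °C
Reagents that add atoms: none
Why: Parikh–Doering oxidation converts the secondary C16 carbinol to the ketone without glycol cleavage; this chloride-free activated DMSO is chosen because Swern conditions would already oxidise the primary triethylsilyl ether.

Step 17
Reactants: 24 13-hydroxy-6,16-diketone
Product: 25 13-(triethylsilyloxy)-6,16-diketone
Conditions: TESOTf, 2,6-lutidine, CH2Cl2, −78 °C
Reagents that add atoms: triethylsilyl triflate, CC[Si](CC)(CC)OS(=O)(=O)C(F)(F)F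
Why: Silylation of the tertiary 13-hydroxyl, so that the ylide in step 18, the base and triflimide in step 19 and the Swern reagent in step 23 meet no free hydroxyl.

Step 18
Reactants: 25 13-(triethylsilyloxy)-6,16-diketone
Product: 26 16-methylene C6 ketone (13-OTES; 20-OTES; 3β-OTBS; 19-methyl ester)
Conditions: Ph3PCH3Br, KOt-Bu, THF, 0 °C to rt
Reagents that add atoms: methyltriphenylphosphonium bromide, C[P+](c1ccccc1)(c1ccccc1)c1ccccc1.[Br-]
Why: Wittig methylenation of the C16 ketone; the C6 ketone, flanked by the quaternary C8 and by a C5 methine that lies between two quaternary carbons, is too hindered to react.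

Step 19
Reactants: 26 16-methylene C6 ketone
Product: 28 C5=C6 enol triflate (6-OTf; 16-methylene), via potassium enolate 27 (not isolated)
Conditions: KHMDS, THF, −78 to 0 °C; PhNTf2
Reagents that add atoms: N-phenylbis(trifluoromethanesulfonimide), O=S(=O)(N(c1ccccc1)S(=O)(=O)C(F)(F)F)C(F)(F)F
Why: C5–H is the only α-hydrogen of the C6 ketone, so enolisation is regiospecific and O-triflation gives the C5=C6 enol triflate, erasing the provisional C5 centre.

Step 20
Reactants: 28 C5=C6 enol triflate
Product: 29 C5=C6 enoate (C7 ester as its TMSE ester on C6)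
Conditions: Pd(OAc)2 (10 mol%), PPh3, CO (1 atm), Me3SiCH2CH2OH, Et3N, DMF, 60 °C
Reagents that add atoms: carbon monoxide, [C-]#[O+]; 2-(trimethylsilyl)ethanol, C[Si](C)(C)CCO
Why: Palladium-catalysed alkoxycarbonylation of the vinyl triflate introduces C7; it is run only after the allyl group has been consumed, because an acylpalladium at C6 would otherwise insert the C8 allyl alkene faster than it is trapped by the alcohol. The TMSE ester is chosen so that fluoride can cleave it at the end.

Step 21
Reactants: 29 C5=C6 enoate
Product: 30 saturated 7-TMSE ester with 5β-H (C6 epimers)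
Conditions: SmI2 (4 equiv), HMPA, t-BuOH, THF, 0 °C
Reagents that add atoms: none
Why: SmI2/HMPA conjugate reduction: electron transfer to the enoate is followed by protonation at C5 from the β face, because the α face is screened by the axial C19 ester and by C20; this gives the trans A/B fusion. C6 is set in step 22.

Step 22
Reactants: 30 saturated 7-TMSE ester (C6 epimers)
Product: 31 saturated 7-TMSE ester with 5β-H and 6α-H (C7 on the β face)
Conditions: KOt-Bu (0.3 equiv), t-BuOH/THF, rt
Reagents that add atoms: none
Why: Equilibration through the ester enolate with a hindered alkoxide should place C7 on the β face, trans to C4 on C5, the less crowded and more stable arrangement; the C19 ester has no α-hydrogen and is unaffected.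

Step 23
Reactants: 31 saturated 7-TMSE ester with 20-OTES
Product: 32 C20 aldehyde (19-methyl ester; 7-TMSE ester; 3β-OTBS; 13-OTES)
Conditions: (COCl)2, DMSO, CH2Cl2, −78 to −30 °C; Et3N
Reagents that add atoms: none
Why: Under Swern conditions a primary triethylsilyl ether is cleaved and oxidised in one operation while the tertiary TES and secondary TBS ethers persist, so C20 goes to the aldehyde without a free C20 alcohol that would lactonise onto the 1,3-diaxial C19 ester.

Step 24
Reactants: 32 C20 aldehyde
Product: 33 20-oxo 19-carboxylic acid (7-TMSE ester; 3β-OTBS; 13-OTES)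
Conditions: LiOH, THF/H2O, 0 °C to rt; pH 4 buffer
Reagents that add atoms: lithium hydroxide, [Li+].[OH-]
Why: Hydroxide adds to the C20 aldehyde and the hydrate oxygen attacks the 1,3-diaxial C19 ester (neighbouring-group-assisted saponification), so the otherwise inert neopentyl methyl ester is cleaved under mild conditions that the hindered C7 ester should survive; O3 is still silylated, so no retro-aldol at C3–C4 can occur.

Step 25
Reactants: 33 20-oxo 19-carboxylic acid
Product: 34 target, 3β,13-dihydroxy-20-oxogibberell-16-ene-7,19-dioic acid (CNP0236431.1)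
Conditions: Bu4NF, THF, rt to 45 °C; pH 3 phosphate buffer
Reagents that add atoms: none
Why: Fluoride removes the three silicon-based groups (TBS on O3, TES on O13, the TMSE ester by β-elimination); C19 is a carboxylate at this stage, which prevents retro-aldol epimerisation at C3, and the mild acidification spares the tertiary allylic alcohol.

## Compound list

1 | methyl 2,6-dimethoxybenzoate | COC(=O)c1c(OC)cccc1OC | starting material
2 | potassium dienolate from two-electron reduction of 1 | COC([O-])=C1C(OC)=CCC=C1OC.[K+] | intermediate
3 | methyl 2,6-dimethoxy-1-methylcyclohexa-2,5-diene-1-carboxylate | COC(=O)C1(C)C(OC)=CCC=C1OC | intermediate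
4 | methyl 1-methyl-2,6-dioxocyclohexane-1-carboxylate | COC(=O)C1(C)C(=O)CCCC1=O | intermediate
5 | methyl (1R,6S)-6-hydroxy-1-methyl-2-oxocyclohexane-1-carboxylate (OH cis to CH3, trans to CO2CH3) | O=C1CCC[C@H](O)[C@@]1(C)C(=O)OC | intermediate
6 | methyl (1R,6S)-6-(tert-butyldimethylsilyloxy)-1-methyl-2-oxocyclohexane-1-carboxylate | O=C1CCC[C@H](O[Si](C)(C)C(C)(C)C)[C@@]1(C)C(=O)OC | intermediate
7 | lithium enolate of 6 (C5=C10 enolate) | [Li+].[O-]C1=CCC[C@H](O[Si](C)(C)C(C)(C)C)[C@@]1(C)C(=O)OC | intermediate
8 | lithium aldolate (C10–CH2OLi; both C10 epimers) | O=C1C(C[O-])CC[C@H](O[Si](C)(C)C(C)(C)C)[C@@]1(C)C(=O)OC.[Li+] | intermediate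
9 | methyl (1R,6S)-6-(tert-butyldimethylsilyloxy)-1-methyl-2-oxo-3-[(triethylsilyloxy)methyl]cyclohexane-1-carboxylate (both epimers at ring carbon 3) | O=C1C(CO[Si](CC)(CC)CC)CC[C@H](O[Si](C)(C)C(C)(C)C)[C@@]1(C)C(=O)OC | intermediate
10 | potassium enolate of 9 (C5=C10 enolate) | [K+].[O-]C1=C(CO[Si](CC)(CC)CC)CC[C@H](O[Si](C)(C)C(C)(C)C)[C@@]1(C)C(=O)OC | intermediate
11 | methyl (1R,6S)-6-(tert-butyldimethylsilyloxy)-1-methyl-3-[(triethylsilyloxy)methyl]-2-(trifluoromethylsulfonyloxy)cyclohex-2-ene-1-carboxylate (ring A enol triflate) | O=S(=O)(OC1=C(CO[Si](CC)(CC)CC)CC[C@H](O[Si](C)(C)C(C)(C)C)[C@@]1(C)C(=O)OC)C(F)(F)F | intermediate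
12 | 3-methoxybenzyl alcohol | COc1cccc(CO)c1 | starting material
13 | (5-methoxycyclohexa-1,4-dien-1-yl)methanol | COC1=CCC=C(CO)C1 | intermediate
14 | (1,4-dithiaspiro[4.5]dec-7-en-7-yl)methanol | OCC1=CCCC2(C1)SCCS2 | intermediate
15 | 1,4-dithiaspiro[4.5]dec-7-ene-7-carbaldehyde (ring C enal) | O=CC1=CCCC2(C1)SCCS2 | intermediate
16 | methyl (1S,6S)-6-(tert-butyldimethylsilyloxy)-2-[(1,4-dithiaspiro[4.5]dec-7-en-7-yl)(hydroxy)methyl]-1-methyl-3-[(triethylsilyloxy)methyl]cyclohex-2-ene-1-carboxylate (both carbinol epimers) | OC(C1=C(CO[Si](CC)(CC)CC)CC[C@H](O[Si](C)(C)C(C)(C)C)[C@@]1(C)C(=O)OC)C1=CCCC2(C1)SCCS2 | intermediate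
17 | methyl (1S,6S)-6-(tert-butyldimethylsilyloxy)-2-(1,4-dithiaspiro[4.5]dec-7-ene-7-carbonyl)-1-methyl-3-[(triethylsilyloxy)methyl]cyclohex-2-ene-1-carboxylate (ring A / ring C dienone) | O=C(C1=C(CO[Si](CC)(CC)CC)CC[C@H](O[Si](C)(C)C(C)(C)C)[C@@]1(C)C(=O)OC)C1=CCCC2(C1)SCCS2 | intermediate
18 | allyltrimethylsilane | C=CC[Si](C)(C)C | starting material
19 | difluoroboron C5=C6 enolate of the allylated tricycle | C=CC[C@]12CC3(CC[C@H]1[C@]1(CO[Si](CC)(CC)CC)CC[C@H](O[Si](C)(C)C(C)(C)C)[C@@](C)(C(=O)OC)C1=C2OB(F)F)SCCS3 | intermediate
20 | A/B/C tricyclic C6 ketone: 8β-allyl; 9β-H; 10α-CH2OTES; 5β-H; 4β-CH3; 4α-CO2CH3; 3β-OTBS; C13 1,3-dithiolane | C=CC[C@]12CC3(CC[C@H]1[C@]1(CO[Si](CC)(CC)CC)CC[C@H](O[Si](C)(C)C(C)(C)C)[C@@](C)(C(=O)OC)[C@H]1C2=O)SCCS3 | intermediate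
21 | A/B/C tricyclic 6,13-diketone (8β-allyl; otherwise as 20) | C=CC[C@]12CC(=O)CC[C@H]1[C@]1(CO[Si](CC)(CC)CC)CC[C@H](O[Si](C)(C)C(C)(C)C)[C@@](C)(C(=O)OC)[C@H]1C2=O | intermediate
22 | keto aldehyde: 8β-(2-oxoethyl) 6,13-diketone | O=CC[C@]12CC(=O)CC[C@H]1[C@]1(CO[Si](CC)(CC)CC)CC[C@H](O[Si](C)(C)C(C)(C)C)[C@@](C)(C(=O)OC)[C@H]1C2=O | intermediate
23 | tetracyclic 13,16-diol with C6 ketone (ring D closed; C16 carbinol either epimer) | OC1C[C@]23C[C@@]1(O)CC[C@H]2[C@]1(CO[Si](CC)(CC)CC)CC[C@H](O[Si](C)(C)C(C)(C)C)[C@@](C)(C(=O)OC)[C@H]1C3=O | intermediate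
24 | 13-hydroxy-6,16-diketone | O=C1C[C@]23C[C@@]1(O)CC[C@H]2[C@]1(CO[Si](CC)(CC)CC)CC[C@H](O[Si](C)(C)C(C)(C)C)[C@@](C)(C(=O)OC)[C@H]1C3=O | intermediate
25 | 13-(triethylsilyloxy)-6,16-diketone | O=C1C[C@]23C[C@@]1(O[Si](CC)(CC)CC)CC[C@H]2[C@]1(CO[Si](CC)(CC)CC)CC[C@H](O[Si](C)(C)C(C)(C)C)[C@@](C)(C(=O)OC)[C@H]1C3=O | intermediate
26 | 16-methylene C6 ketone (13-OTES; 20-OTES; 3β-OTBS; 19-methyl ester) | C=C1C[C@]23C[C@@]1(O[Si](CC)(CC)CC)CC[C@H]2[C@]1(CO[Si](CC)(CC)CC)CC[C@H](O[Si](C)(C)C(C)(C)C)[C@@](C)(C(=O)OC)[C@H]1C3=O | intermediate
27 | potassium C5=C6 enolate of 26 | C=C1C[C@]23C[C@@]1(O[Si](CC)(CC)CC)CC[C@H]2[C@]1(CO[Si](CC)(CC)CC)CC[C@H](O[Si](C)(C)C(C)(C)C)[C@@](C)(C(=O)OC)C1=C3[O-].[K+] | intermediate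
28 | C5=C6 enol triflate (6-OTf; 16-methylene) | C=C1C[C@]23C[C@@]1(O[Si](CC)(CC)CC)CC[C@H]2[C@]1(CO[Si](CC)(CC)CC)CC[C@H](O[Si](C)(C)C(C)(C)C)[C@@](C)(C(=O)OC)C1=C3OS(=O)(=O)C(F)(F)F | intermediate
29 | C5=C6 enoate, 7-TMSE ester | C=C1C[C@]23C[C@@]1(O[Si](CC)(CC)CC)CC[C@H]2[C@]1(CO[Si](CC)(CC)CC)CC[C@H](O[Si](C)(C)C(C)(C)C)[C@@](C)(C(=O)OC)C1=C3C(=O)OCC[Si](C)(C)C | intermediate
30 | saturated 7-TMSE ester, 5β-H, C6 epimers | C=C1C[C@]23C[C@@]1(O[Si](CC)(CC)CC)CC[C@H]2[C@]1(CO[Si](CC)(CC)CC)CC[C@H](O[Si](C)(C)C(C)(C)C)[C@@](C)(C(=O)OC)[C@H]1C3C(=O)OCC[Si](C)(C)C | intermediate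
31 | saturated 7-TMSE ester, 5β-H, 6α-H (C7 β) | C=C1C[C@]23C[C@@]1(O[Si](CC)(CC)CC)CC[C@H]2[C@]1(CO[Si](CC)(CC)CC)CC[C@H](O[Si](C)(C)C(C)(C)C)[C@@](C)(C(=O)OC)[C@H]1[C@@H]3C(=O)OCC[Si](C)(C)C | intermediate
32 | C20 aldehyde (19-methyl ester; 7-TMSE ester; 3β-OTBS; 13-OTES) | C=C1C[C@]23C[C@@]1(O[Si](CC)(CC)CC)CC[C@H]2[C@]1(C=O)CC[C@H](O[Si](C)(C)C(C)(C)C)[C@@](C)(C(=O)OC)[C@H]1[C@@H]3C(=O)OCC[Si](C)(C)C | intermediate
33 | 20-oxo 19-carboxylic acid (7-TMSE ester; 3β-OTBS; 13-OTES) | C=C1C[C@]23C[C@@]1(O[Si](CC)(CC)CC)CC[C@H]2[C@]1(C=O)CC[C@H](O[Si](C)(C)C(C)(C)C)[C@@](C)(C(=O)O)[C@H]1[C@@H]3C(=O)OCC[Si](C)(C)C | intermediate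
34 | 3β,13-dihydroxy-20-oxogibberell-16-ene-7,19-dioic acid (CNP0236431.1) | C=C1C[C@]23C[C@@]1(O)CC[C@H]2[C@]1(C=O)CC[C@H](O)[C@@](C)(C(=O)O)[C@H]1[C@@H]3C(=O)O | target

## Step count and least certain steps

Total: 25 steps. Longest linear sequence: 22 steps (steps 1–6 and 10–25); steps 7–9 form the ring C branch.

**Step 12 (key step).** The most likely failure is partitioning of the cationic intermediates away from C8 allylation. Closure onto the fully substituted C10 is slow, so the allylsilane may add to the C8=C9 enone before ring closure, or the oxyallyl cation may lose a proton from C14 or C9 or suffer a 1,2-shift towards C5 before it is trapped. The second uncertainty is incomplete facial control of the conrotation, since it depends on ring A reacting through the diaxial conformer. Fallback: separate the ring closure from the C8–C15 bond formation. Starting from 17, BF3·OEt2 and Et3SiH (CH2Cl2, −78 to 0 °C) would effect a hydride-interrupted Nazarov closure; the smaller, faster hydride donor gives the same ketone whichever end of the oxyallyl cation it attacks, namely the C8–H tricyclic ketone F1. Kinetic deprotonation of F1 with LDA at the more accessible C8–H (C5–H lies between two quaternary carbons) and alkylation with allyl bromide on the β face, anti to C11, would return to 20.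

**Step 3.** The most likely failure is reduction of the wrong enantiotopic carbonyl (hydroxyl cis to the ester) if the substrate does not react through the ester-chelated conformer, or over-reduction to the diol. Fallback: from 4, reduce with Zn(BH4)2 (Et2O, −78 °C), where zinc chelation of ketone and ester enforces hydride delivery anti to the axial methyl. This gives the racemic trans hydroxy ketone, that is 5 together with its enantiomer, methyl (1S,6R)-6-hydroxy-1-methyl-2-oxocyclohexane-1-carboxylate F2. Lipase-catalysed acetylation with vinyl acetate (Candida antarctica lipase B) should then convert F2 into its acetate, methyl (1S,6R)-6-acetoxy-1-methyl-2-oxocyclohexane-1-carboxylate F3, which is separated. The unreacted alcohol is 5, where the route is rejoined.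

**Step 10.** The most likely failure is slow oxidative addition and slow carbonyl addition at the tetrasubstituted C5, which has a quaternary neighbour, leading to protodetriflation. Fallback: an acylative Stille coupling that forms the same C5–C6 bond at the ketone oxidation level. From 11, Me3SnSnMe3 with Pd(PPh3)4 and LiCl gives the trimethylstannyl analogue of 11 (SnMe3 in place of OTf), stannane F4. From 15, buffered NaClO2 with 2-methyl-2-butene gives 1,4-dithiaspiro[4.5]dec-7-ene-7-carboxylic acid F5, and (COCl)2 converts it into the acid chloride F6. Coupling of F4 with F6 under zerovalent palladium catalysis (Pd2(dba)3, tri(2-furyl)phosphine, CuCl) would give dienone 17 directly, bypassing 16.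

**Step 21.** The most likely failure is sluggish electron transfer, because the ester of 29 is twisted out of conjugation by its quaternary neighbours; this leaves time for unselective hydrogen transfer to C5. Fallback: dissolving-metal reduction of 29 (Li, NH3/THF, 1 equiv t-BuOH, −78 °C, short contact). It is a stronger reductant and proceeds through the dianion, which is protonated at C5 from the β face; the conjugated ester is reduced well before the hindered saturated C19 ester, and the silyl ethers and the isolated alkene are inert. This returns to 30 and makes no new compound.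

**Step 23.** The most likely failure is that the neopentyl-type silyl ether is cleaved faster than the resulting alcohol is oxidised, or resists activation, so that a free C20 hydroxyl closes the δ-lactone onto C19. Fallback: a two-stage sequence from 31. The primary TES group is removed with HF·pyridine buffered with excess pyridine (THF, −20 °C) to give the C20 alcohol F7, which is kept cold and near neutral and oxidised at once with Dess–Martin periodinane and pyridine to return to 32.

## Further compounds

F1 | step 12 | A/B/C tricyclic C6 ketone with H in place of allyl at C8 (8β-H; otherwise as 20) | [C@H]12CC3(CC[C@H]1[C@]1(CO[Si](CC)(CC)CC)CC[C@H](O[Si](C)(C)C(C)(C)C)[C@@](C)(C(=O)OC)[C@H]1C2=O)SCCS3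
F2 | step 3 | methyl (1S,6R)-6-hydroxy-1-methyl-2-oxocyclohexane-1-carboxylate (enantiomer of 5) | O=C1CCC[C@@H](O)[C@]1(C)C(=O)OC
F3 | step 3 | methyl (1S,6R)-6-acetoxy-1-methyl-2-oxocyclohexane-1-carboxylate | O=C1CCC[C@@H](OC(C)=O)[C@]1(C)C(=O)OC
F4 | step 10 | ring A vinylstannane, the trimethylstannyl analogue of 11 | C[Sn](C)(C)C1=C(CO[Si](CC)(CC)CC)CC[C@H](O[Si](C)(C)C(C)(C)C)[C@@]1(C)C(=O)OC
F5 | step 10 | 1,4-dithiaspiro[4.5]dec-7-ene-7-carboxylic acid | OC(=O)C1=CCCC2(C1)SCCS2
F6 | step 10 | 1,4-dithiaspiro[4.5]dec-7-ene-7-carbonyl chloride | ClC(=O)C1=CCCC2(C1)SCCS2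
F0 | step 21 | none | none
F7 | step 23 | C20 alcohol (19-methyl ester; 7-TMSE ester; 3β-OTBS; 13-OTES) | C=C1C[C@]23C[C@@]1(O[Si](CC)(CC)CC)CC[C@H]2[C@]1(CO)CC[C@H](O[Si](C)(C)C(C)(C)C)[C@@](C)(C(=O)OC)[C@H]1[C@@H]3C(=O)OCC[Si](C)(C)C
A1 | alternative 1 | A/B/C tricyclic C13 ketone with 3-(trimethylsilyl)prop-2-ynyl on C8 (product of the Michael closure) | C[Si](C)(C)C#CC[C@]23CC(=O)CC[C@H]2[C@]1(C(OC)OC)CC[C@H](OCOC)[C@@](C)(C(=O)OC)[C@H]1[C@@H]3C(=O)OC
A2 | alternative 1 | ring A/B C6=C8 enoate with a 3-oxobutyl chain on C9 (substrate of the Michael closure) | C[Si](C)(C)C#CCC1=C(C(=O)OC)[C@@H]2[C@](C)(C(=O)OC)[C@@H](OCOC)CC[C@@]2(C(OC)OC)[C@@H]1CCC(C)=O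
A3 | alternative 2 | tetracyclic cycloadduct (C4 geminal diester, C1=C2 alkene, C16 ketone) | O=C1C[C@]23C[C@@]1(OCOC)CC[C@H]2[C@]1(C(OC)OC)C=C[C@H](O[Si](C)(C)C(C)(C)C)C(C(=O)OC)(C(=O)OC)[C@H]1[C@@H]3CO[Si](C)(C)C(C)(C)C
A4 | alternative 2 | C/D bicyclic triene: silyloxydiene on C9 and alkylidene malonate on C6 (substrate of the cycloaddition) | O=C1C[C@@]2(C[C@@]1(OCOC)CC[C@H]2/C(C(OC)OC)=C/C=C/O[Si](C)(C)C(C)(C)C)[C@@H](CO[Si](C)(C)C(C)(C)C)C=C(C(=O)OC)C(=O)OC
A5 | alternative 3 | fully protected target (7,19-dimethyl ester, 3,13-bis-methoxymethyl ether, C20 dimethyl acetal) | C=C1C[C@]23C[C@@]1(OCOC)CC[C@H]2[C@]1(C(OC)OC)CC[C@H](OCOC)[C@@](C)(C(=O)OC)[C@H]1[C@@H]3C(=O)OC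
A6 | alternative 3 | 6-diazo-7-oxo kauranoid with six-membered ring B (substrate of the ring contraction) | C=C1C[C@]23C[C@@]1(OCOC)CC[C@H]2[C@]1(C(OC)OC)CC[C@H](OCOC)[C@@](C)(C(=O)OC)[C@H]1C(=[N+]=[N-])C3=O
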